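Begin from 13, the factor by which the over-reaction step speeds up from zeta to gamma, a larger factor than the 7.0 of the step that makes the target.

    substrate + partner → target (k1 = 0.0094 M⁻¹ s⁻¹, Ea1 = 77.0 kJ mol⁻¹)
    substrate → side product (k2 = 0.0016 s⁻¹, Ea2 = 88.0 kJ mol⁻¹)
    partner + protic impurity → quenched reagent (k3 = 0.049 M⁻¹ s⁻¹, Ea3 = 48.0 kJ mol⁻¹)
    partner → decomposed reagent (k4 = 6.3 × 10⁻⁴ s⁻¹, Ea4 = 93.0 kJ mol⁻¹)
    target → over-reaction product (k5 = 8.1 × 10⁻⁴ s⁻¹, Ea5 = 101 kJ mol⁻¹)
    (constants at 60 °C)

the same everywhere: substrate 0.40 M; partner 0.240 M; protic impurity 0.0200 M; time 12 min

| run | temperature |
|---|---|
| gamma | 85 °C |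
| zeta | 60 °C |

- at 60 °C the constants are as listed, elsewhere as the activation energies make them

- the best flask by amount of target, in percent of the substrate charged; "all alike" if 1.5 percentage points covers them all (gamma / zeta / all alike)
- amount of target at the end, in percent of the substrate charged, gamma
- amount of target at the end, in percent of the substrate charged, zeta

Count lifetimes. Multiply the over-reaction constant at the flask's temperature by the time:

zeta: 0.583; gamma: 7.43

Call this the target's lifetime count: a target standing for a count n keeps the fraction exp(−n), and the gamma count is larger than the zeta count.

Next reckon what zeta makes, holding [partner] at its start: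

substrate consumed: 93.8%; share to target: 58.5%

That pass asks 0.219 M of partner, about what stands after the impurity takes its 0.0200 M, namely 0.220 M, so in this reckoning [partner] falls far from its start during the pass. Holding [partner] at its start is therefore the weak link. Reforge it by taking [partner] at the middle of that amount:

[partner] = 0.110 M; substrate consumed: 85.0%; share to target: 39.3%; target made: 33.4%

Let the made target stand for half of the zeta count:

zeta: 24.9%

For gamma, step one alone at starting [partner] gives substrate a lifetime of 1.06 min. Allow 3 of these for the making, grant gamma the same target made, and let it stand for the rest of the time: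

gamma: 0.142%

So commit to zeta. The forecast names zeta too, with 0.04% for gamma and 23% for zeta, both lower than this reckoning, and says of the cooler flask that “only moderate over-reaction follows”.

The simulation gives zeta, with 0.0274% in gamma and 22.1% in zeta.

In gamma, set the target's lifetime of 1.61 min against the 6.00 min between the half time and the end: that span is half the gamma count, exp of which is 41.1, and the target falls from 1.12% to 0.0274%, a factor of 40.9. In zeta the same span counts only 0.291, the target goes from 24.1% to 22.1%, and its making, 3.02 times its loss at 3.57 min, is less than that loss at 12.0 min, at 0.373 of it.

Its constants were drawn at random within sensible limits; the result is computed.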